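Target was what I wanted to count, but I reckoned first with the fraction of solid substrate left.

| flask | solid substrate | temperature | remark | time |
|---|---|---|---|---|
| alpha | 0.034 M | −16 °C | run made earlier |  |
| gamma | 0.075 M | −8 °C | run made earlier |  |
| Saturday's | 0.050 M | −20 °C |  | 2.0 min |
| Sunday's | 0.050 M |  | at −20 °C until 25 s, from then on at −5 °C | 2.0 min |
| Thursday's | 0.050 M | −5 °C |  | 2.0 min |

| run | time / s | target / % | solid substrate / % |
|---|---|---|---|
| alpha | 15.0 | 30 | 43 |
| alpha | 30.0 | 39 | 0 |
| alpha | 50.0 | 38 | 0 |
| alpha | 60.0 | 36 | 0 |
| alpha | 80.0 | 34 | 0 |
| alpha | 90.0 | 33 | 0 |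
| gamma | 10.0 | 7 | 86 |
| gamma | 12.0 | 10 | 80 |
| gamma | 15.0 | 11 | 71 |
| gamma | 30.0 | 17 | 48 |
| gamma | 40.0 | 20 | 32 |
| gamma | 50.0 | 19 | 12 |

(scatter of a reading: 2 percentage points)

- percent here means solid substrate units held: one target counts as two
- solid substrate is a solid; its amount is given per volume of the solution
- at the start none of the solid substrate is in solution
- what has only dissolved of solid substrate counts as not reacted

- the best flask by amount of target, in percent of the solid substrate charged; "all alike" if 1.5 percentage points covers them all (Saturday's / Sunday's / Thursday's / all alike)
- amount of target at the end, in percent of the solid substrate charged, Saturday's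
- amount of target at the end, in percent of the solid substrate charged, Sunday's
- amount of target at the end, in percent of the solid substrate charged, Thursday's

In the alpha run the solid lost 1.29 mM s⁻¹ up to 15.0 s, and in the gamma run 1.39 mM s⁻¹ between 10.0 s and 50.0 s. Because these nearly agreed across different temperatures and charges, I read the passing into solution as the rate-limiting step of the solid's loss. I kept their mean, 1.34 mM s⁻¹, as the feed, the solid substrate leaving the solid per litre and second. The fraction left is then one minus feed times time over c(solid substrate). For c(solid substrate) = 0.050 M it reaches zero at 37.3 s, well inside the 2.0 min asked.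

The forecast gave 33 % for Saturday's, 11 % for Sunday's and 9 % for Thursday's, with Saturday's best; from the straight fall of the solid it concluded “so dissolution limits the rate”.

The simulation gave 30.2 % for Saturday's, 24.3 % for Sunday's and 22.1 % for Thursday's. Saturday's was best, as forecast, while Sunday's and Thursday's stood 13 percentage points and 13 points above their forecast values.

    starting material + target → side product (k = 6.32 L mol⁻¹ s⁻¹, Ea = 41.0 kJ mol⁻¹)
    2 starting material → target (k = 11.4 L mol⁻¹ s⁻¹, Ea = 45.0 kJ mol⁻¹)
    solid substrate ⇌ starting material, rate k3*(cs3 - [starting material]) while solid is left; crystals form when [starting material] > cs3 (solubility = 38.0 mM, k = 0.0388 s⁻¹)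
    (constants at −20 °C)

The feed put Sunday's solid at 33.0 % at 25 s, where that flask held 37.7 %. In the neighbour like Thursday's but charged with 0.20 M, it put the solid at 19.6 % at 2.0 min, where that flask held 19.6 % and target stood at 6.91 %. Thursday's itself held 0.182 % of starting material at 1.00 min, and at its end the half-life of target by the side step was 61 h, far longer than the 2.0 min. Left ten times as long, Saturday's held 30.1 % at 20.0 min, Sunday's 24.3 % at 20.0 min and Thursday's 22.1 % at 20.0 min.

The runs stem from a simulated flask for substances that don't exist, and the scatter is random.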